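Counted in mM of target instead of percent of the charge, the two earlier runs end closer together than their percentages suggest: from teal to blue the substrate charge rises by a factor of 15.5, but target rises by less, a factor of 2.35.

common to all: free catalyst 2.3 mM
- teal: substrate 11 mM; gas 9 mM (held); run made earlier
- blue: substrate 170 mM; gas 9 mM (held); run made earlier
- west: substrate 200 mM; gas 9.0 mM (held); time 4.0 h
- north: substrate 15 mM; gas 9.0 mM (held); time 4.0 h
- east: substrate 150 mM; gas 9.0 mM (held); time 4.0 h
- south-east: substrate 60 mM; gas 9.0 mM (held); time 4.0 h
- south: substrate 46 mM; gas 9.0 mM (held); time 4.0 h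

| run | time / h | target / % | substrate / % |
|---|---|---|---|
| teal | 0.200 | 38.4 | 53.8 |
| teal | 0.500 | 65.9 | 15.6 |
| teal | 1.00 | 77.6 | 1.5 |
| teal | 1.50 | 79.5 | 1.6 |
| teal | 2.00 | 77.4 | 1.9 |
| teal | 3.00 | 78.9 | 0 |
| blue | 0.200 | 3.2 | 83.9 |
| blue | 0.500 | 4.4 | 60.0 |
| blue | 1.00 | 7.8 | 22.5 |
| blue | 1.50 | 9.9 | 3.4 |
| blue | 2.00 | 11.7 | 1.4 |
| blue | 3.00 | 12.0 | 0.3 |

(readings scatter by 1 percentage point)

- at the start none of the gas is in solution

1. the flasks put in order of amount of target, in percent of the substrate charged, best first, at 4.0 h (west / north / east / south-east / south)
2. the same order at 30 h (west / north / east / south-east / south)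
3. the amount of target, in percent of the substrate charged of the flask you put first, at 4.0 h
4. the amount of target, in percent of the substrate charged of the flask you put last, at 4.0 h

At their last readings teal holds 8.68 mM of target and 0 % of substrate, while blue holds 20.4 mM of target and 0.3 % of substrate, so I read both as finished. With gas and free catalyst held as in those runs, I let the yield Y, target as a fraction of the substrate charge c, follow Y = G/(c + h). Through the two runs this gives h = 17.5 mM, the charge at which target reaches half of G, and the target ceiling G = 22.5 mM, the mM of target that this curve approaches as the charge grows. My curve therefore ranks the flasks by charge, smallest first, with north at 69.2 % and west at 10.3 %, and I expect the same order at 30 h.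

The forecast, made separately, gives north > south > south-east > east > west at 4.0 h and north > south > south-east > east > west at 30 h, with north at 68 % and west at 11 %. Its ground is this: “Target in mM is therefore roughly the cap multiplied by the consumption time, plus a tail of about 5 mM, so percent falls steadily with charge.”

The flasks give north > south > south-east > east > west at 4.0 h, with north at 71.9 % and west at 9.70 %, so the forecast stands. At 30 h the order is north > south > south-east > east > west, with north still at 71.9 %, so in north waiting longer gains nothing.

    reagent + free catalyst → catalyst intermediate A (k = 3.10 L mol⁻¹ s⁻¹)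
    substrate + target → side product (k = 0.0290 L mol⁻¹ s⁻¹)
    catalyst intermediate A ⇌ catalyst intermediate B (K = 2.90, k = 3.00 s⁻¹)
    substrate + catalyst intermediate B → catalyst intermediate C (k = 0.700 L mol⁻¹ s⁻¹)
    gas ⇌ reagent, rate k5*(csat - [reagent]) (kL = 0.0130 s⁻¹)
    catalyst intermediate C ⇌ free catalyst + target (K = 0.0220 M, k = 0.0270 s⁻¹)

In north at 0.0882 h, substrate has a half-life of 0.25 h by its step with catalyst intermediate B, whereas catalyst intermediate C has a half-life of 0.43 min by its forward step alone, far shorter. At 4.00 h, with substrate at 0 %, north holds 0 % of its catalyst as catalyst intermediate C, 0 % as free catalyst, 74.4 % as catalyst intermediate B and 25.6 % as catalyst intermediate A, so at that moment the resting state is the pair of intermediates B and A. The ceiling 22.5 mM, taken with h = 17.5 mM, puts north at 69.2 % against the 71.9 % it holds, and it puts the neighbour of north charged with 38 mM of substrate at 40.5 %, where that flask holds 45.5 %.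

The runs come from a simulation on assumed constants, and the scatter is random.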